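**Retrosynthetic overview**

- The C7–O benzoate goes on last, by selective primary benzoylation of a triol. That triol comes from removing the acetonide that ties C7–O to C6–O. The C2 and C5 benzoates go on before that, while C1–OH is tertiary and inert.
- The cyclohexene ring is closed at C1–C2 by a SmI2 ketone–aldehyde pinacol coupling of a masked Z-configured keto-enal, giving the cis C1/C2 diol anti to C6–O.
- The masked keto-enal comes from a C5–C6 bond made by L-proline anti-aldol of 2,2-dimethyl-1,3-dioxan-5-one with cis-butenedial (from 2,5-dimethoxy-2,5-dihydrofuran). In the same flask the adduct closes twice (dihydrofuran lactol, then bridging hemiketal); this key step sets C5 and C6.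
- Ring order: the dioxane is bought (it carries C7–C1–C6). The dihydrofuran and the bridging 1,3-dioxane form together in step 1 and are both temporary. The cyclohexene forms in step 2 as those two rings open. The dioxane is removed in step 4.

Assumption: atom labels C1–C7 are those of the target (C1 = carbinol carbon bearing the CH2O carbon C7; C2 and C5 = benzoyloxy carbons; C3=C4 = alkene; C6 = CHOH) and are used for every intermediate.

**Route**

Step 1
Reactants: 1 2,2-dimethyl-1,3-dioxan-5-one; 2 2,5-dimethoxy-2,5-dihydrofuran (commercial cis/trans mixture)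
Product: 5 (1S,2S,7S,9S)-4,4-dimethyl-3,5,8,12-tetraoxatricyclo[7.2.1.0^{2,7}]dodec-10-en-7-ol (bridged hemiketal), via (Z)-but-2-enedial 3 (not isolated), via open-chain aldol adduct 4 (not isolated)
Conditions: 2, H2O, AcOH (5 mol %), 40 °C, 2 h; then 1 (2 equiv), L-proline (30 mol %), DMF, 4 °C, 72 h
Reagents that add atoms: water, O
Why: Proposed new method: the L-proline enamine of 1 adds through the hydrogen-bonded Houk–List transition state to the re face of one aldehyde of 3 and gives the anti aldol with C5 (S) and C6 (S), as in the known proline-catalysed aldols of this ketone; the Z-γ-hydroxy enal then closes to the 2,5-dihydrofuran lactol (which takes the second aldehyde out of play) and the lactol OH adds to the hydrate-prone α,α'-dialkoxy ketone, so two rings form in one flask; closest known reaction type: proline-catalysed direct anti-aldol of 2,2-dimethyl-1,3-dioxan-5-one with aldehydes, followed by anhydro-sugar-type hemiketalisation.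

Step 2
Reactants: 5 bridged hemiketal
Product: 6 (4aS,5S,8S,8aS)-2,2-dimethyl-4a,5,8,8a-tetrahydro-4H-1,3-benzodioxine-4a,5,8-triol
Conditions: SmI2 (3 equiv), t-BuOH (3 equiv), THF, −40 → 23 °C
Reagents that add atoms: none
Why: Intramolecular SmI2 pinacol coupling of the ketone and the Z-enal; 5 is the closed ring–chain tautomer of keto-enal 4, and the small share of open form present at equilibrium is drained by single-electron reduction, while the samarium-chelated transition state gives the cis C1/C2 diol with both new C–O bonds anti to the C6 alkoxy group, as in SmI2 carbocyclisations of sugar-derived keto-aldehydes.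

Step 3
Reactants: 6 triol
Product: 7 (4aS,5S,8S,8aS)-4a-hydroxy-2,2-dimethyl-4a,5,8,8a-tetrahydro-4H-1,3-benzodioxine-5,8-diyl dibenzoate
Conditions: BzCl (2.5 equiv), pyridine, DMAP (10 mol %), CH2Cl2, 0 → 23 °C
Reagents that add atoms: benzoyl chloride, O=C(Cl)c1ccccc1
Why: DMAP-catalysed O-acylation; the two secondary allylic alcohols (C2, C5) react and the tertiary C1–OH does not, and no stereocentre is touched.

Step 4
Reactants: 7 dibenzoate acetonide
Product: 8 (1S,4S,5R,6S)-5,6-dihydroxy-5-(hydroxymethyl)cyclohex-2-ene-1,4-diyl dibenzoate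
Conditions: AcOH/H2O (4:1), 45 °C
Reagents that add atoms: none
Why: Acid-catalysed acetal hydrolysis; the six-membered acetonide is expected to cleave faster than the benzoates migrate or ionise, and no stereocentre is touched.

Step 5
Reactants: 8 triol dibenzoate
Product: 9 [(1R,2S,5S,6S)-2,5-bis(benzoyloxy)-1,6-dihydroxycyclohex-3-en-1-yl]methyl benzoate (target)
Conditions: BzCl (1.05 equiv), 2,4,6-collidine, CH2Cl2, −40 → −10 °C
Reagents that add atoms: benzoyl chloride, O=C(Cl)c1ccccc1
Why: Site-selective acylation; the primary C7–OH reacts far faster than the C6–OH (between the quaternary carbon and the C5 benzoate) or the tertiary C1–OH, and no stereocentre is touched.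

**Compound list**

1 | 2,2-dimethyl-1,3-dioxan-5-one | CC1(C)OCC(=O)CO1 | starting material
2 | 2,5-dimethoxy-2,5-dihydrofuran (cis/trans mixture) | COC1C=CC(OC)O1 | starting material
3 | (Z)-but-2-enedial | O=C/C=C\C=O | intermediate
4 | (4S)-4-[(1S,2Z)-1-hydroxy-4-oxobut-2-en-1-yl]-2,2-dimethyl-1,3-dioxan-5-one (open-chain aldol adduct; open ring–chain tautomer of 5) | CC1(C)OCC(=O)[C@H]([C@@H](O)/C=C\C=O)O1 | intermediate
5 | (1S,2S,7S,9S)-4,4-dimethyl-3,5,8,12-tetraoxatricyclo[7.2.1.0^{2,7}]dodec-10-en-7-ol (bridged hemiketal; the acetonide dioxane is cis-fused, the alkene sits in the two-carbon bridge) | CC1(C)OC[C@]2(O)O[C@H]3C=C[C@H](O3)[C@@H]2O1 | intermediate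
6 | (4aS,5S,8S,8aS)-2,2-dimethyl-4a,5,8,8a-tetrahydro-4H-1,3-benzodioxine-4a,5,8-triol | CC1(C)OC[C@]2(O)[C@@H](O)C=C[C@H](O)[C@@H]2O1 | intermediate
7 | (4aS,5S,8S,8aS)-4a-hydroxy-2,2-dimethyl-4a,5,8,8a-tetrahydro-4H-1,3-benzodioxine-5,8-diyl dibenzoate | CC1(C)OC[C@]2(O)[C@@H](OC(=O)c3ccccc3)C=C[C@H](OC(=O)c3ccccc3)[C@@H]2O1 | intermediate
8 | (1S,4S,5R,6S)-5,6-dihydroxy-5-(hydroxymethyl)cyclohex-2-ene-1,4-diyl dibenzoate | OC[C@]1(O)[C@@H](OC(=O)c2ccccc2)C=C[C@H](OC(=O)c2ccccc2)[C@@H]1O | intermediate
9 | [(1R,2S,5S,6S)-2,5-bis(benzoyloxy)-1,6-dihydroxycyclohex-3-en-1-yl]methyl benzoate | O=C(OC[C@]1(O)[C@@H](OC(=O)c2ccccc2)C=C[C@H](OC(=O)c2ccccc2)[C@@H]1O)c1ccccc1 | target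

**Step count**

Total steps: 5. Longest linear sequence: 5 (from 1).

**Steps most likely to fail, with fallbacks**

The first is step 1. Free cis-butenedial may isomerise to the E-dial under amine catalysis, or take the enamine in a conjugate sense. The hemiketal may also not close fully; the monocyclic keto-lactol would still enter step 2. The fallback sets out from 1 and returns at 5, carrying the Z-alkene as an alkyne. L-Proline-catalysed aldol of 1 with commercial 4,4-diethoxybut-2-ynal gives (4S)-4-[(1S)-4,4-diethoxy-1-hydroxybut-2-yn-1-yl]-2,2-dimethyl-1,3-dioxan-5-one F1. Semi-hydrogenation (H2, Pd on CaCO3 poisoned with Pb(OAc)2, quinoline, EtOAc) gives (4S)-4-[(1S,2Z)-4,4-diethoxy-1-hydroxybut-2-en-1-yl]-2,2-dimethyl-1,3-dioxan-5-one F2. Mild hydrolysis of the diethyl acetal (oxalic acid, wet THF, 23 °C) frees the aldehyde, which closes to 5.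

The second is step 2. The enal ketyl may be reduced in a 1,4 sense or lose the C5 oxygen, and unmasking of 5 may be slow. The fallback sets out from 5 and returns at 6, replacing the reductive coupling by olefination, metathesis and dihydroxylation. Double Wittig methylenation of 5 (Ph3P=CH2 from Ph3PCH3Br and KN(SiMe3)2, THF; both masked carbonyls open under the reaction) gives the triene (4R)-4-[(1S,2Z)-1-hydroxypenta-2,4-dien-1-yl]-2,2-dimethyl-5-methylidene-1,3-dioxane F3. Ring-closing metathesis with RuCl2(=CHPh)(PCy3)(H2IMes), the second-generation Grubbs catalyst, gives the cyclohexa-1,3-diene (8S,8aR)-2,2-dimethyl-8,8a-dihydro-4H-1,3-benzodioxin-8-ol F4. Dihydroxylation (OsO4 2 mol %, N-methylmorpholine N-oxide, acetone/H2O) of the electron-richer trisubstituted C1=C2 alkene, from the face anti to the C6–O bond, gives 6.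

The third is step 4. Warm acid may move the C5 benzoate to C6–OH or ionise the allylic benzoates. The fallback sets out from 6 and returns at 9, removing the acetonide before any ester is present. Treating 6 with AcOH/H2O (4:1) gives the pentaol (1S,2S,3S,6S)-1-(hydroxymethyl)cyclohex-4-ene-1,2,3,6-tetrol F5. Site-selective tribenzoylation (BzCl 3.1 equiv, 2,4,6-collidine, CH2Cl2, −40 → 0 °C) then gives 9 directly. The primary and the two allylic hydroxyls at C2 and C5 should react before the C6–OH and the tertiary C1–OH, but this selectivity is less certain than in step 5.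

**Further compounds**

F1 | step 1 | (4S)-4-[(1S)-4,4-diethoxy-1-hydroxybut-2-yn-1-yl]-2,2-dimethyl-1,3-dioxan-5-one | CC1(C)OCC(=O)[C@H]([C@@H](O)C#CC(OCC)OCC)O1
F2 | step 1 | (4S)-4-[(1S,2Z)-4,4-diethoxy-1-hydroxybut-2-en-1-yl]-2,2-dimethyl-1,3-dioxan-5-one | CC1(C)OCC(=O)[C@H]([C@@H](O)/C=C\C(OCC)OCC)O1
F3 | step 2 | (4R)-4-[(1S,2Z)-1-hydroxypenta-2,4-dien-1-yl]-2,2-dimethyl-5-methylidene-1,3-dioxane | CC1(C)OCC(=C)[C@H]([C@@H](O)/C=C\C=C)O1
F4 | step 2 | (8S,8aR)-2,2-dimethyl-8,8a-dihydro-4H-1,3-benzodioxin-8-ol | CC1(C)OCC2=CC=C[C@H](O)[C@@H]2O1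
F5 | step 4 | (1S,2S,3S,6S)-1-(hydroxymethyl)cyclohex-4-ene-1,2,3,6-tetrol | OC[C@]1(O)[C@@H](O)C=C[C@H](O)[C@@H]1O
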